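The cyclopentane ring is closed last, at the lactone oxidation level. In the α-methyl-α,β-unsaturated δ-lactone that maps onto the pyran ring (O2–C3(=O)–C4=C4a), C4a is the β-carbon, so a primary C5 radical tethered through C6–C7 to C7a adds to it 5-exo, forges C4a–C5 and delivers the cis-fused cyclopenta[c]pyranone in one operation. The radical is released by reductive decarboxylation of an N-acyloxyphthalimide. The precursor 22 is a trans-5,6-disubstituted 3-methyl-5,6-dihydropyran-2-one with the O-benzyl coumarin on C1 and the pentanoate chain on C7a; C7 comes from (S)-citronellic acid, C1 and C7a from an auxiliary anti-aldol. The acyl side chain is attached afterwards through the ketene acetal triflate of the lactone.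

Key step: step 14

Remark 1: Locants C1–C7a are those of the cyclopenta[c]pyran core of the target and are used for the corresponding atoms of all intermediates; Ar stands for 4-(benzyloxy)-5-methyl-2-oxo-2H-chromen-3-yl.
Remark 2: The magnesium-catalysed anti-aldol of step 5 is assumed to follow the chelated (Z)-enolate model (attack on the face opposite the auxiliary benzyl group), which calls for the (R)-auxiliary.
Remark 3: Compounds 23 and 29 are expected as epimer mixtures at C4 and at the new carbinol carbon; both centres become sp2 later, so the mixtures are carried on.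

Step 1
Reactants: 1 1-(2-hydroxy-6-methylphenyl)ethanone
Product: 2 4-hydroxy-5-methyl-2H-chromen-2-one
Conditions: NaH (3 equiv), (EtO)2CO, toluene, 110 °C; then aq. HCl
Reagents that add atoms: diethyl carbonate, CCOC(=O)OCC
Why: Claisen-type C-acylation of the ketone enolate by the carbonate followed by lactonisation onto the phenoxide is the standard route from 2-hydroxyacetophenones to 4-hydroxycoumarins, and no stereocentre is involved.

Step 2
Reactants: 2 4-hydroxy-5-methyl-2H-chromen-2-one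
Product: 4 4-chloro-5-methyl-2-oxo-2H-chromene-3-carbaldehyde, via iminium chloride 3 (not isolated)
Conditions: POCl3 (3 equiv), DMF, 0 → 60 °C; then ice–water
Reagents that add atoms: N,N-dimethylformamide, CN(C)C=O (formyl carbon); phosphoryl chloride, O=P(Cl)(Cl)Cl (chlorine); water, O (formyl oxygen)
Why: The Vilsmeier–Haack reaction of a 4-hydroxycoumarin should formylate the nucleophilic C3 and exchange the vinylogous acid hydroxyl for chloride in one pot, the iminium salt being hydrolysed on aqueous work-up.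

Step 3
Reactants: 4 4-chloro-5-methyl-2-oxo-2H-chromene-3-carbaldehyde
Product: 5 4-(benzyloxy)-5-methyl-2-oxo-2H-chromene-3-carbaldehyde
Conditions: BnOH (1.1 equiv), K2CO3, MeCN, 0 °C → rt
Reagents that add atoms: benzyl alcohol, OCc1ccccc1
Why: Addition–elimination (vinylogous acyl substitution) of the alcohol at C4, which is activated by both the lactone and the formyl group, should replace chloride under mild carbonate base without consuming the aldehyde.

Step 4
Reactants: 6 (3S)-3,7-dimethyloct-6-enoic acid [(S)-citronellic acid]; 7 (4R)-4-benzyl-1,3-oxazolidin-2-one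
Product: 9 (4R)-4-benzyl-3-[(3S)-3,7-dimethyloct-6-enoyl]-1,3-oxazolidin-2-one, via mixed pivalic anhydride 8 (not isolated)
Conditions: t-BuCOCl, Et3N, THF, −20 °C; then 7, LiCl, −20 °C → rt
Reagents that add atoms: none
Why: N-Acylation of the oxazolidinone through the mixed pivalic anhydride under LiCl/Et3N conditions is the routine entry to such imides and leaves the C7 methyl stereocentre and the trisubstituted alkene untouched.

Step 5
Reactants: 9 (4R)-4-benzyl-3-[(3S)-3,7-dimethyloct-6-enoyl]-1,3-oxazolidin-2-one; 5 4-(benzyloxy)-5-methyl-2-oxo-2H-chromene-3-carbaldehyde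
Product: 11 (4R)-4-benzyl-3-[(2S,3S)-2-{(R)-Ar(hydroxy)methyl}-3,7-dimethyloct-6-enoyl]-1,3-oxazolidin-2-one, via trimethylsilyl ether 10 (not isolated)
Conditions: MgCl2 (0.2 equiv), Et3N (2 equiv), Me3SiCl (1.5 equiv), EtOAc, rt; then 1 M HCl, THF, rt
Reagents that add atoms: none
Why: In this magnesium-halide-catalysed direct anti-aldol reaction of an N-acyloxazolidinone (Evans-type auxiliary aldol), soft enolisation gives the chelated (Z)-magnesium enolate, the non-enolisable aldehyde 5 adds on the face opposite the auxiliary benzyl group through a boat-like transition state and silylation of the aldolate turns the catalyst over, which should set the future C7a (2S in 11) and C1 (carbinol R) in the anti relationship with the auxiliary overriding the remote C7 methyl centre.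

Step 6
Reactants: 11 (4R)-4-benzyl-3-[(2S,3S)-2-{(R)-Ar(hydroxy)methyl}-3,7-dimethyloct-6-enoyl]-1,3-oxazolidin-2-one
Product: 12 (4R)-4-benzyl-3-[(2S,3S)-2-{(R)-Ar(triethylsilyloxy)methyl}-3,7-dimethyloct-6-enoyl]-1,3-oxazolidin-2-one
Conditions: Et3SiOTf, 2,6-lutidine, CH2Cl2, −78 → 0 °C
Reagents that add atoms: triethylsilyl trifluoromethanesulfonate, CC[Si](CC)(CC)OS(=O)(=O)C(F)(F)F
Why: Silylation of the hindered secondary alcohol with the silyl triflate and 2,6-lutidine at low temperature is reliable and should block retro-aldol and elimination pathways in the steps that follow.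

Step 7
Reactants: 12 (4R)-4-benzyl-3-[(2S,3S)-2-{(R)-Ar(triethylsilyloxy)methyl}-3,7-dimethyloct-6-enoyl]-1,3-oxazolidin-2-one
Product: 13 (2R,3S)-2-{(R)-Ar(triethylsilyloxy)methyl}-3,7-dimethyloct-6-en-1-ol
Conditions: NaBH4 (4 equiv), THF/H2O (4:1), 0 °C → rt
Reagents that add atoms: none
Why: Borohydride reduction of an N-acyloxazolidinone in aqueous THF (reductive auxiliary cleavage) should be selective for the activated exocyclic imide carbonyl over the far less electrophilic 4-alkoxycoumarin lactone and releases the auxiliary without touching the α-stereocentre.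

Step 8
Reactants: 13 (2R,3S)-2-{(R)-Ar(triethylsilyloxy)methyl}-3,7-dimethyloct-6-en-1-ol
Product: 14 (2S,3S)-2-{(R)-Ar(triethylsilyloxy)methyl}-3,7-dimethyloct-6-enal
Conditions: Dess–Martin periodinane, NaHCO3, CH2Cl2, 0 °C → rt
Reagents that add atoms: none
Why: Dess–Martin oxidation under bicarbonate buffer should give the α-branched aldehyde without epimerisation at C7a or loss of the silyl ether.

Step 9
Reactants: 14 (2S,3S)-2-{(R)-Ar(triethylsilyloxy)methyl}-3,7-dimethyloct-6-enal
Product: 15 methyl (2Z,4R,5S)-4-{(R)-Ar(triethylsilyloxy)methyl}-2,5,9-trimethyldeca-2,8-dienoate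
Conditions: (CF3CH2O)2P(O)CH(CH3)CO2Me, KN(SiMe3)2, 18-crown-6, THF, −78 °C
Reagents that add atoms: methyl 2-[bis(2,2,2-trifluoroethoxy)phosphoryl]propanoate, COC(=O)C(C)P(=O)(OCC(F)(F)F)OCC(F)(F)F
Why: Still–Gennari olefination with the bis(trifluoroethyl) phosphonopropionate under dissociating conditions should give the (Z)-trisubstituted enoate through fast, irreversible elimination of the kinetic adduct, and the low temperature protects the α-stereocentre.

Step 10
Reactants: 15 methyl (2Z,4R,5S)-4-{(R)-Ar(triethylsilyloxy)methyl}-2,5,9-trimethyldeca-2,8-dienoate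
Product: 17 (5R,6R)-6-Ar-3-methyl-5-[(2S)-6-methylhept-5-en-2-yl]-5,6-dihydro-2H-pyran-2-one, via hydroxy ester 16 (not isolated)
Conditions: camphorsulfonic acid (0.1 equiv), CH2Cl2/MeOH (5:1), rt; then toluene, 50 °C
Reagents that add atoms: none
Why: Acid-catalysed methanolysis of the triethylsilyl ether frees the C1 hydroxyl, which should lactonise onto the cis-disposed methyl ester (intramolecular transesterification) to give the six-membered unsaturated lactone with both stereocentres unchanged.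

Step 11
Reactants: 17 (5R,6R)-6-Ar-3-methyl-5-[(2S)-6-methylhept-5-en-2-yl]-5,6-dihydro-2H-pyran-2-one
Product: 19 (4S)-4-[(2R,3R)-2-Ar-5-methyl-6-oxo-3,6-dihydro-2H-pyran-3-yl]pentanal, via diol 18 (not isolated)
Conditions: OsO4 (2 mol %), NaIO4 (4 equiv), 2,6-lutidine (2 equiv), dioxane/H2O (3:1), rt
Reagents that add atoms: osmium tetroxide, O=[Os](=O)(=O)=O (oxygen donor); sodium periodate, [Na+].[O-]I(=O)(=O)=O (terminal oxidant)
Why: In this Lemieux–Johnson oxidation OsO4 should dihydroxylate the electron-rich trisubstituted side-chain alkene far faster than the electron-poor enoate or the tetrasubstituted coumarin double bond, and periodate cleaves the diol to the aldehyde.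

Step 12
Reactants: 19 (4S)-4-[(2R,3R)-2-Ar-5-methyl-6-oxo-3,6-dihydro-2H-pyran-3-yl]pentanal
Product: 20 (4S)-4-[(2R,3R)-2-Ar-5-methyl-6-oxo-3,6-dihydro-2H-pyran-3-yl]pentanoic acid
Conditions: NaClO2, NaH2PO4, 2-methylbut-2-ene, t-BuOH/H2O, rt
Reagents that add atoms: sodium chlorite, [Na+].[O-]Cl=O
Why: Pinnick oxidation should convert the aldehyde into the acid under buffered conditions that leave the lactone, the benzyl enol ether and the enoate untouched, the hypochlorite being scavenged by the alkene additive.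

Step 13
Reactants: 20 (4S)-4-[(2R,3R)-2-Ar-5-methyl-6-oxo-3,6-dihydro-2H-pyran-3-yl]pentanoic acid; 21 N-hydroxyphthalimide
Product: 22 1,3-dioxoisoindolin-2-yl (4S)-4-[(2R,3R)-2-Ar-5-methyl-6-oxo-3,6-dihydro-2H-pyran-3-yl]pentanoate
Conditions: i-PrN=C=N-i-Pr, DMAP (0.1 equiv), CH2Cl2, 0 °C → rt
Reagents that add atoms: none
Why: Carbodiimide (Steglich-type) esterification of the acid with N-hydroxyphthalimide should give the redox-active ester under neutral conditions that do not epimerise C7a.

Step 14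
Reactants: 22 1,3-dioxoisoindolin-2-yl (4S)-4-[(2R,3R)-2-Ar-5-methyl-6-oxo-3,6-dihydro-2H-pyran-3-yl]pentanoate
Product: 23 (1R,4aS,7S,7aR)-1-Ar-4,7-dimethylhexahydrocyclopenta[c]pyran-3(1H)-one (C4 epimers)
Conditions: Ru(bpy)3(PF6)2 (1 mol %), Hantzsch ester (1.5 equiv), i-Pr2NEt·HBF4 (1 equiv), degassed CH2Cl2 (0.02 M), blue LEDs (450 nm), rt
Reagents that add atoms: none
Why: The photoexcited divalent ruthenium complex is quenched reductively by the Hantzsch ester, and the monovalent ruthenium species so formed transfers one electron to the phthalimide ester of 22, whose radical anion fragments to phthalimide anion, CO2 and the primary C5 radical. This radical adds to C4a, the β-carbon of the α-methyl unsaturated lactone, and the tertiary α-acyl radical at C4 is then quenched by hydrogen transfer from the oxidised dihydropyridine (or by reduction and protonation); the closest known reaction type is the reductive decarboxylative Giese addition of N-acyloxyphthalimides, here in its intramolecular form. The cyclopentane (C4a, C5, C6, C7, C7a) closes in the 5-exo-trig mode. C4a is controlled by the tether, which is anchored at C7a and can reach only the face of C4a syn to the C7a–C7 bond, so the ring fusion is cis; C4 is set by hydrogen delivery to a planar radical and does not matter because step 15 makes it sp2. The step needs cyclisation to outrun premature hydrogen transfer to the C5 radical and a 1,5-hydrogen shift from C1–H, which the fast, polarity-matched closure of a nucleophilic alkyl radical onto an enoate held three atoms away should secure, helped by high dilution. It also needs electron transfer to the redox-active ester only, which its much less negative reduction potential relative to coumarin and enoate should provide.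

Step 15
Reactants: 23 (1R,4aS,7S,7aR)-1-Ar-4,7-dimethylhexahydrocyclopenta[c]pyran-3(1H)-one (C4 epimers)
Product: 24 (1R,4aS,7S,7aR)-1-Ar-4,7-dimethyl-1,4a,5,6,7,7a-hexahydrocyclopenta[c]pyran-3-yl trifluoromethanesulfonate
Conditions: KN(SiMe3)2 (1.2 equiv), PhNTf2 (1.3 equiv), THF/DMPU, −78 °C
Reagents that add atoms: N-phenylbis(trifluoromethanesulfonimide), O=S(=O)(N(c1ccccc1)S(=O)(=O)C(F)(F)F)C(F)(F)F
Why: Kinetic deprotonation at C4, the only enolisable position, and O-sulfonylation of the lactone enolate should give the cyclic ketene acetal triflate, which erases the C4 stereocentre so that both epimers of 23 converge.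

Step 16
Reactants: 25 (2R)-2-hydroxy-3-methylbutanoic acid
Product: 26 methyl (2R)-2-hydroxy-3-methylbutanoate
Conditions: MeOH, H2SO4 (cat.), 65 °C
Reagents that add atoms: methanol, CO
Why: Fischer esterification of the α-hydroxy acid in excess methanol should proceed without touching the stereocentre.

Step 17
Reactants: 26 methyl (2R)-2-hydroxy-3-methylbutanoate
Product: 27 methyl (2R)-3-methyl-2-(triethylsilyloxy)butanoate
Conditions: Et3SiCl, imidazole, CH2Cl2, 0 °C → rt
Reagents that add atoms: chlorotriethylsilane, CC[Si](Cl)(CC)CC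
Why: Silylation of the secondary alcohol with the silyl chloride and imidazole is routine and does not affect the stereocentre.

Step 18
Reactants: 27 methyl (2R)-3-methyl-2-(triethylsilyloxy)butanoate
Product: 28 (2R)-3-methyl-2-(triethylsilyloxy)butanal
Conditions: i-Bu2AlH (1.1 equiv), CH2Cl2, −78 °C; then aq. KNa tartrate
Reagents that add atoms: none
Why: Half-reduction of the α-silyloxy methyl ester with the aluminium hydride at −78 °C should stop at the aldehyde because the tetrahedral aluminium hemiacetal is stabilised by the α-oxygen, and the aldehyde is used at once to avoid racemisation.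

Step 19
Reactants: 24 (1R,4aS,7S,7aR)-1-Ar-4,7-dimethyl-1,4a,5,6,7,7a-hexahydrocyclopenta[c]pyran-3-yl trifluoromethanesulfonate; 28 (2R)-3-methyl-2-(triethylsilyloxy)butanal
Product: 29 (2R)-1-[(1R,4aS,7S,7aR)-1-Ar-4,7-dimethyl-1,4a,5,6,7,7a-hexahydrocyclopenta[c]pyran-3-yl]-3-methyl-2-(triethylsilyloxy)butan-1-ol (carbinol epimers)
Conditions: CrCl2 (4 equiv), NiCl2 (2 mol %), DMF, rt
Reagents that add atoms: none
Why: In this Nozaki–Hiyama–Kishi coupling zerovalent nickel inserts into the alkenyl C–OTf bond, transmetalation gives an alkenylchromium species that should add chemoselectively to the aldehyde in the presence of lactone, benzyl ether and silyl ether, and the new carbinol stereocentre is inconsequential because it is oxidised next.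

Step 20
Reactants: 29 (2R)-1-[(1R,4aS,7S,7aR)-1-Ar-4,7-dimethyl-1,4a,5,6,7,7a-hexahydrocyclopenta[c]pyran-3-yl]-3-methyl-2-(triethylsilyloxy)butan-1-ol (carbinol epimers)
Product: 30 (2R)-1-[(1R,4aS,7S,7aR)-1-Ar-4,7-dimethyl-1,4a,5,6,7,7a-hexahydrocyclopenta[c]pyran-3-yl]-3-methyl-2-(triethylsilyloxy)butan-1-one
Conditions: Dess–Martin periodinane, NaHCO3, CH2Cl2, 0 °C → rt
Reagents that add atoms: none
Why: Dess–Martin oxidation of the allylic alcohol should give the enol-ether-conjugated ketone (a vinylogous ester) under buffered conditions that do not epimerise the α-silyloxy stereocentre.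

Step 21
Reactants: 30 (2R)-1-[(1R,4aS,7S,7aR)-1-Ar-4,7-dimethyl-1,4a,5,6,7,7a-hexahydrocyclopenta[c]pyran-3-yl]-3-methyl-2-(triethylsilyloxy)butan-1-one
Product: 31 (2R)-1-[(1R,4aS,7S,7aR)-1-Ar-4,7-dimethyl-1,4a,5,6,7,7a-hexahydrocyclopenta[c]pyran-3-yl]-2-hydroxy-3-methylbutan-1-one
Conditions: HF·pyridine, pyridine, THF, 0 °C → rt
Reagents that add atoms: none
Why: Fluoride-mediated cleavage of the triethylsilyl ether with buffered HF·pyridine should be mild enough to leave the benzyl enol ether, the vinylogous ester and the α-stereocentre intact.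

Step 22
Reactants: 31 (2R)-1-[(1R,4aS,7S,7aR)-1-Ar-4,7-dimethyl-1,4a,5,6,7,7a-hexahydrocyclopenta[c]pyran-3-yl]-2-hydroxy-3-methylbutan-1-one
Product: 32 (2R)-1-[(1R,4aS,7S,7aR)-1-Ar-4,7-dimethyl-1,4a,5,6,7,7a-hexahydrocyclopenta[c]pyran-3-yl]-3-methyl-1-oxobutan-2-yl acetate
Conditions: Ac2O, pyridine, DMAP (cat.), CH2Cl2, 0 °C
Reagents that add atoms: acetic anhydride, CC(=O)OC(C)=O
Why: DMAP-catalysed acetylation of the secondary α-hydroxy ketone is fast at 0 °C, so enolisation of the ketone and hence epimerisation is not expected.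

Step 23
Reactants: 32 (2R)-1-[(1R,4aS,7S,7aR)-1-Ar-4,7-dimethyl-1,4a,5,6,7,7a-hexahydrocyclopenta[c]pyran-3-yl]-3-methyl-1-oxobutan-2-yl acetate
Product: 33 (2R)-1-[(1R,4aS,7S,7aR)-1-(4-hydroxy-5-methyl-2-oxo-2H-chromen-3-yl)-4,7-dimethyl-1,4a,5,6,7,7a-hexahydrocyclopenta[c]pyran-3-yl]-3-methyl-1-oxobutan-2-yl acetate (target)
Conditions: H2 (1 atm), 5% Pd/C, EtOAc, rt
Reagents that add atoms: none
Why: Hydrogenolysis of the benzyl ether of the vinylogous acid should be fast over Pd/C, whereas the tetrasubstituted push–pull alkene, the coumarin and the acetate are expected to be inert under one atmosphere of hydrogen if the reaction is stopped at full conversion.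

Compound list
1 | 1-(2-hydroxy-6-methylphenyl)ethanone | CC(=O)c1c(C)cccc1O | starting material
2 | 4-hydroxy-5-methyl-2H-chromen-2-one | Cc1cccc2oc(=O)cc(O)c12 | intermediate
3 | N-[(4-chloro-5-methyl-2-oxo-2H-chromen-3-yl)methylidene]-N-methylmethanaminium chloride | C[N+](C)=Cc1c(Cl)c2c(C)cccc2oc1=O.[Cl-] | intermediate (not isolated)
4 | 4-chloro-5-methyl-2-oxo-2H-chromene-3-carbaldehyde | O=Cc1c(Cl)c2c(C)cccc2oc1=O | intermediate
5 | 4-(benzyloxy)-5-methyl-2-oxo-2H-chromene-3-carbaldehyde | O=Cc1c(OCc2ccccc2)c2c(C)cccc2oc1=O | intermediate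
6 | (3S)-3,7-dimethyloct-6-enoic acid | OC(=O)C[C@@H](C)CCC=C(C)C | starting material
7 | (4R)-4-benzyl-1,3-oxazolidin-2-one | O=C1N[C@H](Cc2ccccc2)CO1 | starting material
8 | (3S)-3,7-dimethyloct-6-enoic pivalic anhydride | CC(C)(C)C(=O)OC(=O)C[C@@H](C)CCC=C(C)C | intermediate (not isolated)
9 | (4R)-4-benzyl-3-[(3S)-3,7-dimethyloct-6-enoyl]-1,3-oxazolidin-2-one | O=C(C[C@@H](C)CCC=C(C)C)N1[C@H](Cc2ccccc2)COC1=O | intermediate
10 | (4R)-4-benzyl-3-[(2S,3S)-2-{(R)-[4-(benzyloxy)-5-methyl-2-oxo-2H-chromen-3-yl](trimethylsilyloxy)methyl}-3,7-dimethyloct-6-enoyl]-1,3-oxazolidin-2-one | O=C([C@@H]([C@@H](C)CCC=C(C)C)[C@H](c1c(OCc2ccccc2)c2c(C)cccc2oc1=O)O[Si](C)(C)C)N1[C@H](Cc2ccccc2)COC1=O | intermediate (not isolated)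
11 | (4R)-4-benzyl-3-[(2S,3S)-2-{(R)-[4-(benzyloxy)-5-methyl-2-oxo-2H-chromen-3-yl](hydroxy)methyl}-3,7-dimethyloct-6-enoyl]-1,3-oxazolidin-2-one | O=C([C@@H]([C@@H](C)CCC=C(C)C)[C@H](c1c(OCc2ccccc2)c2c(C)cccc2oc1=O)O)N1[C@H](Cc2ccccc2)COC1=O | intermediate
12 | (4R)-4-benzyl-3-[(2S,3S)-2-{(R)-[4-(benzyloxy)-5-methyl-2-oxo-2H-chromen-3-yl](triethylsilyloxy)methyl}-3,7-dimethyloct-6-enoyl]-1,3-oxazolidin-2-one | O=C([C@@H]([C@@H](C)CCC=C(C)C)[C@H](c1c(OCc2ccccc2)c2c(C)cccc2oc1=O)O[Si](CC)(CC)CC)N1[C@H](Cc2ccccc2)COC1=O | intermediate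
13 | (2R,3S)-2-{(R)-[4-(benzyloxy)-5-methyl-2-oxo-2H-chromen-3-yl](triethylsilyloxy)methyl}-3,7-dimethyloct-6-en-1-ol | OC[C@@H]([C@@H](C)CCC=C(C)C)[C@H](c1c(OCc2ccccc2)c2c(C)cccc2oc1=O)O[Si](CC)(CC)CC | intermediate
14 | (2S,3S)-2-{(R)-[4-(benzyloxy)-5-methyl-2-oxo-2H-chromen-3-yl](triethylsilyloxy)methyl}-3,7-dimethyloct-6-enal | O=C[C@@H]([C@@H](C)CCC=C(C)C)[C@H](c1c(OCc2ccccc2)c2c(C)cccc2oc1=O)O[Si](CC)(CC)CC | intermediate
15 | methyl (2Z,4R,5S)-4-{(R)-[4-(benzyloxy)-5-methyl-2-oxo-2H-chromen-3-yl](triethylsilyloxy)methyl}-2,5,9-trimethyldeca-2,8-dienoate | COC(=O)/C(C)=C\[C@@H]([C@@H](C)CCC=C(C)C)[C@H](c1c(OCc2ccccc2)c2c(C)cccc2oc1=O)O[Si](CC)(CC)CC | intermediate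
16 | methyl (2Z,4R,5S)-4-{(R)-[4-(benzyloxy)-5-methyl-2-oxo-2H-chromen-3-yl](hydroxy)methyl}-2,5,9-trimethyldeca-2,8-dienoate | COC(=O)/C(C)=C\[C@@H]([C@@H](C)CCC=C(C)C)[C@H](c1c(OCc2ccccc2)c2c(C)cccc2oc1=O)O | intermediate (not isolated)
17 | (5R,6R)-6-[4-(benzyloxy)-5-methyl-2-oxo-2H-chromen-3-yl]-3-methyl-5-[(2S)-6-methylhept-5-en-2-yl]-5,6-dihydro-2H-pyran-2-one | CC1=C[C@@H]([C@@H](C)CCC=C(C)C)[C@H](c2c(OCc3ccccc3)c3c(C)cccc3oc2=O)OC1=O | intermediate
18 | (5R,6R)-6-[4-(benzyloxy)-5-methyl-2-oxo-2H-chromen-3-yl]-5-[(2S)-5,6-dihydroxy-6-methylheptan-2-yl]-3-methyl-5,6-dihydro-2H-pyran-2-one (carbinol epimers) | CC1=C[C@@H]([C@@H](C)CCC(O)C(C)(C)O)[C@H](c2c(OCc3ccccc3)c3c(C)cccc3oc2=O)OC1=O | intermediate (not isolated)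
19 | (4S)-4-[(2R,3R)-2-[4-(benzyloxy)-5-methyl-2-oxo-2H-chromen-3-yl]-5-methyl-6-oxo-3,6-dihydro-2H-pyran-3-yl]pentanal | CC1=C[C@@H]([C@@H](C)CCC=O)[C@H](c2c(OCc3ccccc3)c3c(C)cccc3oc2=O)OC1=O | intermediate
20 | (4S)-4-[(2R,3R)-2-[4-(benzyloxy)-5-methyl-2-oxo-2H-chromen-3-yl]-5-methyl-6-oxo-3,6-dihydro-2H-pyran-3-yl]pentanoic acid | CC1=C[C@@H]([C@@H](C)CCC(=O)O)[C@H](c2c(OCc3ccccc3)c3c(C)cccc3oc2=O)OC1=O | intermediate
21 | N-hydroxyphthalimide | O=C1c2ccccc2C(=O)N1O | starting material
22 | 1,3-dioxoisoindolin-2-yl (4S)-4-[(2R,3R)-2-[4-(benzyloxy)-5-methyl-2-oxo-2H-chromen-3-yl]-5-methyl-6-oxo-3,6-dihydro-2H-pyran-3-yl]pentanoate | CC1=C[C@@H]([C@@H](C)CCC(=O)ON2C(=O)c3ccccc3C2=O)[C@H](c2c(OCc3ccccc3)c3c(C)cccc3oc2=O)OC1=O | intermediate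
23 | (1R,4aS,7S,7aR)-1-[4-(benzyloxy)-5-methyl-2-oxo-2H-chromen-3-yl]-4,7-dimethylhexahydrocyclopenta[c]pyran-3(1H)-one (C4 epimers) | O=C1C(C)[C@H]2CC[C@H](C)[C@H]2[C@H](c2c(OCc3ccccc3)c3c(C)cccc3oc2=O)O1 | intermediate
24 | (1R,4aS,7S,7aR)-1-[4-(benzyloxy)-5-methyl-2-oxo-2H-chromen-3-yl]-4,7-dimethyl-1,4a,5,6,7,7a-hexahydrocyclopenta[c]pyran-3-yl trifluoromethanesulfonate | O=S(=O)(OC1=C(C)[C@H]2CC[C@H](C)[C@H]2[C@H](c2c(OCc3ccccc3)c3c(C)cccc3oc2=O)O1)C(F)(F)F | intermediate
25 | (2R)-2-hydroxy-3-methylbutanoic acid | CC(C)[C@@H](O)C(=O)O | starting material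
26 | methyl (2R)-2-hydroxy-3-methylbutanoate | CC(C)[C@@H](O)C(=O)OC | intermediate
27 | methyl (2R)-3-methyl-2-(triethylsilyloxy)butanoate | CC(C)[C@@H](O[Si](CC)(CC)CC)C(=O)OC | intermediate
28 | (2R)-3-methyl-2-(triethylsilyloxy)butanal | CC(C)[C@@H](O[Si](CC)(CC)CC)C=O | intermediate
29 | (2R)-1-[(1R,4aS,7S,7aR)-1-[4-(benzyloxy)-5-methyl-2-oxo-2H-chromen-3-yl]-4,7-dimethyl-1,4a,5,6,7,7a-hexahydrocyclopenta[c]pyran-3-yl]-3-methyl-2-(triethylsilyloxy)butan-1-ol (carbinol epimers) | CC(C)[C@@H](O[Si](CC)(CC)CC)C(O)C1=C(C)[C@H]2CC[C@H](C)[C@H]2[C@H](c2c(OCc3ccccc3)c3c(C)cccc3oc2=O)O1 | intermediate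
30 | (2R)-1-[(1R,4aS,7S,7aR)-1-[4-(benzyloxy)-5-methyl-2-oxo-2H-chromen-3-yl]-4,7-dimethyl-1,4a,5,6,7,7a-hexahydrocyclopenta[c]pyran-3-yl]-3-methyl-2-(triethylsilyloxy)butan-1-one | CC(C)[C@@H](O[Si](CC)(CC)CC)C(=O)C1=C(C)[C@H]2CC[C@H](C)[C@H]2[C@H](c2c(OCc3ccccc3)c3c(C)cccc3oc2=O)O1 | intermediate
31 | (2R)-1-[(1R,4aS,7S,7aR)-1-[4-(benzyloxy)-5-methyl-2-oxo-2H-chromen-3-yl]-4,7-dimethyl-1,4a,5,6,7,7a-hexahydrocyclopenta[c]pyran-3-yl]-2-hydroxy-3-methylbutan-1-one | CC(C)[C@@H](O)C(=O)C1=C(C)[C@H]2CC[C@H](C)[C@H]2[C@H](c2c(OCc3ccccc3)c3c(C)cccc3oc2=O)O1 | intermediate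
32 | (2R)-1-[(1R,4aS,7S,7aR)-1-[4-(benzyloxy)-5-methyl-2-oxo-2H-chromen-3-yl]-4,7-dimethyl-1,4a,5,6,7,7a-hexahydrocyclopenta[c]pyran-3-yl]-3-methyl-1-oxobutan-2-yl acetate | CC(=O)O[C@@H](C(=O)C1=C(C)[C@H]2CC[C@H](C)[C@H]2[C@H](c2c(OCc3ccccc3)c3c(C)cccc3oc2=O)O1)C(C)C | intermediate
33 | (2R)-1-[(1R,4aS,7S,7aR)-1-(4-hydroxy-5-methyl-2-oxo-2H-chromen-3-yl)-4,7-dimethyl-1,4a,5,6,7,7a-hexahydrocyclopenta[c]pyran-3-yl]-3-methyl-1-oxobutan-2-yl acetate | CC(=O)O[C@@H](C(=O)C1=C(C)[C@H]2CC[C@H](C)[C@H]2[C@H](c2c(O)c3c(C)cccc3oc2=O)O1)C(C)C | target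

Total step count: 23. Longest linear sequence: 19 steps (steps 1–3, 5–15 and 19–23, from 1 to 33).

Steps most likely to fail

Step 14. The ring closure may lose to premature hydrogen transfer to the primary C5 radical, to a 1,5-hydrogen shift from C1–H, or to slow single-electron reduction of the primary redox-active ester. The fallback keeps the C4a–C5 disconnection but generates the radical by a halogen-based chain process; it sets out from acid 20 and comes back to the route at 23. Hunsdiecker-type iododecarboxylation of 20 (PhI(OAc)2, I2, visible light, benzene, rt) should give (5R,6R)-6-[4-(benzyloxy)-5-methyl-2-oxo-2H-chromen-3-yl]-5-[(2S)-4-iodobutan-2-yl]-3-methyl-5,6-dihydro-2H-pyran-2-one F1. Slow addition of Bu3SnH with azobisisobutyronitrile in benzene at 80 °C (tin-hydride-mediated 5-exo Giese cyclisation, in which the stationary hydride concentration is set by the addition rate) should then close the same bond to give 23.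

Step 19. The coupling may stall through slow oxidative addition or transmetalation at the hindered tetrasubstituted alkenyl triflate, through hydrolysis of the triflate back to the lactone, or through sluggish addition to the α-branched aldehyde. The fallback replaces carbonyl addition by a Stille acylation; it sets out from triflate 24 and hydroxy acid 25 and comes back to the route at 32, which also makes steps 16–18 and 20–22 unnecessary. Stannylation of 24 (Me3SnSnMe3, Pd(PPh3)4, LiCl, THF, 65 °C) should give 4-(benzyloxy)-3-[(1R,4aS,7S,7aR)-4,7-dimethyl-3-(trimethylstannyl)-1,4a,5,6,7,7a-hexahydrocyclopenta[c]pyran-1-yl]-5-methyl-2H-chromen-2-one F2. Acid 25 is acetylated with neat acetyl chloride to (2R)-2-acetoxy-3-methylbutanoic acid F3 and converted with oxalyl chloride and catalytic DMF in CH2Cl2 into (2R)-2-acetoxy-3-methylbutanoyl chloride F4. Palladium-catalysed coupling of F2 with F4 (PdCl2(PPh3)2, CuI, toluene, 70 °C) should give the acetoxy ketone 32 directly.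

Step 5. The aldol may suffer from low conversion with the hindered, doubly ortho-substituted aldehyde, from attack of base at the vinylogous carbonate, or from erosion of anti and facial selectivity. The fallback sets out from the same partners 9 and 5 and comes back to the route at 11, but changes the bond-forming manifold from a catalytic, reversible magnesium aldol to a stoichiometric boron enolate reacting through an open transition state. The (Z)-dibutylboron enolate of 9 is pre-formed (Bu2BOTf, i-Pr2NEt, CH2Cl2, −78 → 0 °C) and treated at −78 °C with aldehyde 5 precomplexed with Et2AlCl. Attack on the boron-chelated enolate, again opposite the auxiliary benzyl group, is known to favour the anti-aldol, and oxidative work-up (H2O2, pH 7 buffer) should give 11. This fallback makes no new compound (F0).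

Further compounds
F1 | step 14 | (5R,6R)-6-[4-(benzyloxy)-5-methyl-2-oxo-2H-chromen-3-yl]-5-[(2S)-4-iodobutan-2-yl]-3-methyl-5,6-dihydro-2H-pyran-2-one | CC1=C[C@@H]([C@@H](C)CCI)[C@H](c2c(OCc3ccccc3)c3c(C)cccc3oc2=O)OC1=O
F2 | step 19 | 4-(benzyloxy)-3-[(1R,4aS,7S,7aR)-4,7-dimethyl-3-(trimethylstannyl)-1,4a,5,6,7,7a-hexahydrocyclopenta[c]pyran-1-yl]-5-methyl-2H-chromen-2-one | C[Sn](C)(C)C1=C(C)[C@H]2CC[C@H](C)[C@H]2[C@H](c2c(OCc3ccccc3)c3c(C)cccc3oc2=O)O1
F3 | step 19 | (2R)-2-acetoxy-3-methylbutanoic acid | CC(C)[C@@H](OC(C)=O)C(=O)O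
F4 | step 19 | (2R)-2-acetoxy-3-methylbutanoyl chloride | CC(C)[C@@H](OC(C)=O)C(Cl)=O
F0 | step 5 | none | none
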